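## Retrosynthetic overview

1. Target ⇐ C‑8′ epimerisation (α to the aryl ketone) of the all‑cis hydroxy ketone, the open form of the 7′‑hydroxy furofuran hemiketal through which a furofuran lignan is opened in the biogenesis of 7′‑oxo‑7,9′‑epoxylignans.
2. All‑cis hydroxy ketone ⇐ the biogenetic ring closure O‑9′ → C‑7 inside an 8–8′‑linked dimer, run at the ketone oxidation level: hemiketalisation, then hydride delivery to the oxocarbenium ion sets the 7,8‑cis relationship.
3. C2‑symmetric (8S,8′S)‑1,4‑diketone diol ⇐ catalytic asymmetric double hydroxymethylation of a bis(silyl enol ether) with formaldehyde.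
4. 8–8′ bond ⇐ one‑electron oxidative dimerisation of the enolate of 3′,4′,5′‑trimethoxyacetophenone.
5. Ring order: the tetrahydrofuran is the only ring and is closed in the last step.

Assumption: in step 3 the (S,S)‑ligand/Sc(OTf)3 catalyst is taken to give the S configuration at each new stereocentre; the sense must be confirmed on the first run, and the (R,R)‑ligand is equally available.

## Route

Step 1
Reactants: 1 3′,4′,5′‑trimethoxyacetophenone (two molecules)
Product: 3 1,4‑bis(3,4,5‑trimethoxyphenyl)butane‑1,4‑dione, via lithium enolate 2 (not isolated)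
Conditions: LiN(iPr)2 (1.05 equiv), THF, −78 °C; CuCl2 (1.1 equiv), DMF, −78 °C to rt
Reagents that add atoms: none
Why: Oxidative enolate homocoupling, in which CuCl2 oxidises the lithium enolate by one electron to an α‑keto radical that dimerises at carbon (the laboratory counterpart of the 8–8′ radical coupling of two phenylpropanoid units), and no stereocentre is formed.

Step 2
Reactants: 3 1,4‑bis(3,4,5‑trimethoxyphenyl)butane‑1,4‑dione
Product: 5 (1Z,3Z)‑1,4‑bis(3,4,5‑trimethoxyphenyl)‑1,4‑bis(trimethylsilyloxy)buta‑1,3‑diene, via mono(silyl enol ether) 4 (not isolated)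
Conditions: LiN(SiMe3)2 (2.3 equiv), Me3SiCl (2.6 equiv, present from the start), THF, −78 to 0 °C; pentane, filtration, used crude
Reagents that add atoms: chlorotrimethylsilane, C[Si](C)(C)Cl
Why: Silyl enol ether formation by kinetic enolisation with internal Me3SiCl quench, in which the first enolate is trapped before it can attack the second carbonyl, the second deprotonation can only occur at the remaining CH2, and aryl ketone enolates are silylated with Z geometry, so no stereocentre is involved.

Step 3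
Reactants: 5 (1Z,3Z)‑1,4‑bis(3,4,5‑trimethoxyphenyl)‑1,4‑bis(trimethylsilyloxy)buta‑1,3‑diene, 6 formaldehyde (aqueous)
Product: 8 (2S,3S)‑2,3‑bis(hydroxymethyl)‑1,4‑bis(3,4,5‑trimethoxyphenyl)butane‑1,4‑dione, via mono‑hydroxymethyl enol ether 7 (not isolated)
Conditions: Sc(OTf)3 (0.2 equiv), (S,S)‑6,6′‑bis(1‑hydroxy‑2,2‑dimethylpropyl)‑2,2′‑bipyridine (0.24 equiv), 37% aq. CH2O (10 equiv), DME/H2O 9:1, −20 °C; aq. NaHCO3; chromatography
Reagents that add atoms: formaldehyde, C=O
Why: Proposed new method: each Z‑silyl enol ether terminus of 5 undergoes a Lewis‑acid‑catalysed Mukaiyama aldol addition to formaldehyde held in the chiral Sc(OTf)3–bipyridine complex, the first addition (giving 7) leaves the second enol ether intact and the same catalyst face selection then sets C‑8′, so both new stereocentres are S and the C2‑symmetric diol 8 is enriched in ee at the expense of a separable meso isomer, the closest known reaction being the catalytic asymmetric hydroxymethylation of propiophenone‑type silicon enolates with aqueous formaldehyde.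

Step 4
Reactants: 8 (2S,3S)‑2,3‑bis(hydroxymethyl)‑1,4‑bis(3,4,5‑trimethoxyphenyl)butane‑1,4‑dione
Product: 12 [(3R,4S,5S)‑4‑(hydroxymethyl)‑5‑(3,4,5‑trimethoxyphenyl)oxolan‑3‑yl](3,4,5‑trimethoxyphenyl)methanone, via keto lactol 9 (not isolated), via all‑cis hydroxy ketone 10 (not isolated), via bicyclic hemiketal 11 (not isolated)
Conditions: Et3SiH (1.2 equiv, added over 1 h), BF3·OEt2 (1.5 equiv), CH2Cl2, −78 °C; aq. NaHCO3; then K2CO3 (0.5 equiv), MeOH, rt
Reagents that add atoms: none
Why: Reductive cycloetherification by ionic hydrogenation, in which O‑9′ adds to the C‑7 ketone, BF3 ionises lactol 9 to a 2‑aryl oxocarbenium ion and Et3SiH delivers hydride to the face opposite the cis C‑8 and C‑8′ substituents, which sets C‑7 as S (aryl cis to CH2OH) in 10, and K2CO3 then epimerises the only acidic stereocentre, C‑8′ next to the ketone, from the crowded all‑cis array (reversibly masked as hemiketal 11) to the trans ketone 12, which can no longer close to a hemiketal.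

## Compound list

1 | 3′,4′,5′‑trimethoxyacetophenone | CC(=O)c1cc(OC)c(OC)c(OC)c1 | starting material
2 | lithium 1‑(3,4,5‑trimethoxyphenyl)ethen‑1‑olate | [Li]OC(=C)c1cc(OC)c(OC)c(OC)c1 | intermediate (not isolated)
3 | 1,4‑bis(3,4,5‑trimethoxyphenyl)butane‑1,4‑dione | O=C(CCC(=O)c1cc(OC)c(OC)c(OC)c1)c1cc(OC)c(OC)c(OC)c1 | intermediate
4 | (Z)‑1,4‑bis(3,4,5‑trimethoxyphenyl)‑4‑(trimethylsilyloxy)but‑3‑en‑1‑one | C[Si](C)(C)O/C(=C\CC(=O)c1cc(OC)c(OC)c(OC)c1)c1cc(OC)c(OC)c(OC)c1 | intermediate (not isolated)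
5 | (1Z,3Z)‑1,4‑bis(3,4,5‑trimethoxyphenyl)‑1,4‑bis(trimethylsilyloxy)buta‑1,3‑diene | C[Si](C)(C)O/C(c1cc(OC)c(OC)c(OC)c1)=C\C=C(/O[Si](C)(C)C)c1cc(OC)c(OC)c(OC)c1 | intermediate
6 | formaldehyde | C=O | starting material
7 | (2S,3Z)‑2‑(hydroxymethyl)‑1,4‑bis(3,4,5‑trimethoxyphenyl)‑4‑(trimethylsilyloxy)but‑3‑en‑1‑one | COc1cc(cc(OC)c1OC)C(=O)[C@H](CO)/C=C(\O[Si](C)(C)C)c1cc(OC)c(OC)c(OC)c1 | intermediate (not isolated)
8 | (2S,3S)‑2,3‑bis(hydroxymethyl)‑1,4‑bis(3,4,5‑trimethoxyphenyl)butane‑1,4‑dione | COc1cc(cc(OC)c1OC)C(=O)[C@H](CO)[C@@H](CO)C(=O)c1cc(OC)c(OC)c(OC)c1 | intermediate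
9 | [(3S,4S)‑5‑hydroxy‑4‑(hydroxymethyl)‑5‑(3,4,5‑trimethoxyphenyl)oxolan‑3‑yl](3,4,5‑trimethoxyphenyl)methanone, both anomers at C‑5 | OC[C@@H]1[C@H](C(=O)c2cc(OC)c(OC)c(OC)c2)COC1(O)c1cc(OC)c(OC)c(OC)c1 | intermediate (not isolated)
10 | [(3S,4S,5S)‑4‑(hydroxymethyl)‑5‑(3,4,5‑trimethoxyphenyl)oxolan‑3‑yl](3,4,5‑trimethoxyphenyl)methanone, aryl, CH2OH and aroyl all cis | COc1cc(C(=O)[C@@H]2CO[C@H](c3cc(OC)c(OC)c(OC)c3)[C@@H]2CO)cc(OC)c1OC | intermediate (not isolated)
11 | (1S,5S,6S)‑2,6‑bis(3,4,5‑trimethoxyphenyl)‑3,7‑dioxabicyclo[3.3.0]octan‑2‑ol, cis‑fused, 6‑aryl endo, both anomers at C‑2 | COc1cc(cc(OC)c1OC)[C@H]1OC[C@@H]2[C@H]1COC2(O)c1cc(OC)c(OC)c(OC)c1 | intermediate (not isolated)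
12 | [(3R,4S,5S)‑4‑(hydroxymethyl)‑5‑(3,4,5‑trimethoxyphenyl)oxolan‑3‑yl](3,4,5‑trimethoxyphenyl)methanone, aryl cis to CH2OH, aroyl trans to CH2OH | COc1cc(C(=O)[C@H]2CO[C@H](c3cc(OC)c(OC)c(OC)c3)[C@@H]2CO)cc(OC)c1OC | target

Stereochemical bookkeeping (lignan numbering):
- C‑8 (S) is set in step 3 and never touched again.
- C‑7 (S) is set in step 4 by hydride delivery anti to the C‑8 substituent.
- C‑8′ is set S in step 3 and is deliberately inverted to R by base in step 4.
- The SMILES of 12 is identical to the target string.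

## Step count and risks

Total steps: 4. Longest linear sequence: 4 (1 → 3 → 5 → 8 → 12).

The three steps most likely to fail are steps 3, 4 and 1; step 2 is a routine double silylation.

**Step 3 (asymmetric double hydroxymethylation).**
- The diene may hydrolyse faster than it adds formaldehyde.
- The free hydroxyl of 7 may add to the remaining enol ether.
- The 1,4‑dicarbonyl may dehydrate to a 2,5‑diarylfuran.
- The sense or level of induction on this substrate is untested.
- Any meso diol must be removed here, because it would give racemic product in step 4.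

Fallback, setting out from 5 and coming back at 12: enantiocontrol is moved from catalysis to a late enzymatic resolution. Diene 5 is hydroxymethylated with aqueous formaldehyde and achiral Yb(OTf)3 in THF/H2O at rt. This gives 8 as the racemate, that is together with (2R,3R)‑diketone diol F1, plus some meso (2R,3S)‑diketone diol F2. The mixture is taken through the conditions of step 4; the meso isomer gives the trans product directly, so everything converges on 12 together with its mirror image, the (3S,4R,5R)‑hydroxy ketone F3. A lipase (Pseudomonas cepacia lipase, vinyl acetate, t‑BuOMe, rt; enzyme and sense chosen by screening) then acetylates the primary alcohol of F3 to the (2R,3R,4S)‑acetate F4. Unreacted 12 is separated by chromatography.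

**Step 4 (mono reductive cycloetherification and epimerisation).**
- Product 10 can close a second time through 11 and be reduced again to the doubly cyclised furofuran. This should be slower than the first closure, because a cis‑fused bicycle has to form next to an endo aryl group, but the selectivity is not guaranteed.
- Warming with BF3 could ionise the new benzylic ether and erode the 7,8‑cis relationship.
- Acid could divert the 1,4‑diketone to a furan.

Fallback, setting out from 8 and coming back at 11: 8 is driven completely, with Et3SiH (4 equiv) and BF3·OEt2 in CH2Cl2 at −78 °C, to the C2‑symmetric (1S,2S,5S,6S)‑2,6‑bis(3,4,5‑trimethoxyphenyl)‑3,7‑dioxabicyclo[3.3.0]octane F5, with both aryl groups endo. One ring is then reopened oxidatively, as in the biogenesis. DDQ (1.0 equiv) in CH2Cl2/H2O at 0 °C abstracts hydride from one of the two equivalent, exposed exo benzylic C–H bonds, and water captures the oxocarbenium ion to give hemiketal 11. The K2CO3/MeOH treatment of step 4 then gives 12. Doubly oxidised material is 8 again and is returned to the reduction.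

**Step 1 (oxidative enolate dimerisation).**
- The heterogeneous CuCl2 oxidation can stall.
- Aldol condensation or α‑chlorination of the electron‑rich ketone can compete.

Fallback, setting out from 1 and coming back at 3: the 8–8′ bond is made by polar alkylation. Ketone 1 is α‑brominated with CuBr2 in EtOAc/CHCl3 at reflux to 2‑bromo‑1‑(3,4,5‑trimethoxyphenyl)ethan‑1‑one F6. F6 is then coupled with a second equivalent of 1 through its zinc enolate (ZnCl2, Et2NH, t‑BuOH, toluene, rt) to give 3.

## Further compounds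

F1 | step 3 | (2R,3R)‑2,3‑bis(hydroxymethyl)‑1,4‑bis(3,4,5‑trimethoxyphenyl)butane‑1,4‑dione | COc1cc(cc(OC)c1OC)C(=O)[C@@H](CO)[C@H](CO)C(=O)c1cc(OC)c(OC)c(OC)c1
F2 | step 3 | meso (2R,3S)‑2,3‑bis(hydroxymethyl)‑1,4‑bis(3,4,5‑trimethoxyphenyl)butane‑1,4‑dione | COc1cc(cc(OC)c1OC)C(=O)[C@H](CO)[C@H](CO)C(=O)c1cc(OC)c(OC)c(OC)c1
F3 | step 3 | [(3S,4R,5R)‑4‑(hydroxymethyl)‑5‑(3,4,5‑trimethoxyphenyl)oxolan‑3‑yl](3,4,5‑trimethoxyphenyl)methanone | COc1cc(C(=O)[C@@H]2CO[C@@H](c3cc(OC)c(OC)c(OC)c3)[C@H]2CO)cc(OC)c1OC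
F4 | step 3 | [(2R,3R,4S)‑4‑(3,4,5‑trimethoxybenzoyl)‑2‑(3,4,5‑trimethoxyphenyl)oxolan‑3‑yl]methyl acetate | COc1cc(C(=O)[C@@H]2CO[C@@H](c3cc(OC)c(OC)c(OC)c3)[C@H]2COC(C)=O)cc(OC)c1OC
F5 | step 4 | (1S,2S,5S,6S)‑2,6‑bis(3,4,5‑trimethoxyphenyl)‑3,7‑dioxabicyclo[3.3.0]octane | COc1cc(cc(OC)c1OC)[C@H]1OC[C@@H]2[C@H]1CO[C@@H]2c1cc(OC)c(OC)c(OC)c1
F6 | step 1 | 2‑bromo‑1‑(3,4,5‑trimethoxyphenyl)ethan‑1‑one | O=C(CBr)c1cc(OC)c(OC)c(OC)c1
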